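**Retrosynthetic overview**
- Last bond: C13–O9, by a dehydrogenative (oxa-Wacker) spirocyclisation of a 9α-hydroxy 3-alkyl-2,5-dihydrofuran. This closes the tetrahydrofuran ring, creates the spiro centre C13 and unveils the C14=C15 enol ether in one operation.
- C12–C13: reductive C(sp3)–C(sp2) coupling of a primary bromide with 2,5-dihydrofuran-3-yl triflate.
- Ring B oxygens: C9–O and C6–O from a singlet-oxygen [4+2] on a ring B dienyl acetate, then C6 reduction with an O7→O6 acetyl shift that also releases the C7 ketone.
- Rings A and B with C5 and C10 are bought as (+)-sclareolide: lactone opening/dehydration, reduction, bromination, allylic oxidation.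
- Ring order: decalin (purchased) → dihydrofuran ring attached intact → spiro tetrahydrofuran ring last.

Assumption: the SMILES is read as the (5S,6S,8S,9R,10S,13R) isomer, i.e. 6β-OAc (axial), 8α-CH3, 9α-O, normal labdane series; labdane numbering is used throughout.

**Route**

Step 1
Reactants: 1 (+)-sclareolide
Product: 2 methyl 13,14,15,16-tetranorlabd-8-en-12-oate
Conditions: conc. H2SO4, MeOH, 25 °C; AgNO3–SiO2 chromatography
Reagents that add atoms: methanol, CO
Why: Acid-catalysed lactone methanolysis with E1 dehydration of the tertiary C8 alcohol under equilibrating conditions (Fischer esterification/dehydration) gives the thermodynamic tetrasubstituted 8,9-alkene as the major ester, the minor alkene isomers being removed on silver nitrate silica, while C5 and C10 are untouched.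

Step 2
Reactants: 2 methyl 13,14,15,16-tetranorlabd-8-en-12-oate
Product: 3 13,14,15,16-tetranorlabd-8-en-12-ol
Conditions: LiAlH4, THF, 0 °C
Reagents that add atoms: none
Why: Standard hydride reduction of an ester to the primary alcohol; the isolated tetrasubstituted alkene is inert.

Step 3
Reactants: 3 13,14,15,16-tetranorlabd-8-en-12-ol
Product: 4 12-bromo-13,14,15,16-tetranorlabd-8-ene
Conditions: CBr4, PPh3, CH2Cl2, 0 °C
Reagents that add atoms: carbon tetrabromide, BrC(Br)(Br)Br
Why: Appel bromination of an unhindered primary alcohol under neutral conditions gives a handle that survives the later oxidations and is directly usable in the coupling.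

Step 4
Reactants: 4 12-bromo-13,14,15,16-tetranorlabd-8-ene
Product: 5 12-bromo-13,14,15,16-tetranorlabd-8-en-7-one
Conditions: CrO3, 3,5-dimethylpyrazole, CH2Cl2, −20 °C
Reagents that add atoms: chromium trioxide, O=[Cr](=O)=O
Why: Allylic oxidation with the CrO3–3,5-dimethylpyrazole complex attacks the ring methylene C7 in preference to C11 (deactivated by the β-bromine and crowded by C10) and the C17 methyl, giving the 8-en-7-one.

Step 5
Reactants: 5 12-bromo-13,14,15,16-tetranorlabd-8-en-7-one
Product: 6 12-bromo-13,14,15,16-tetranorlabda-6,8-dien-7-yl acetate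
Conditions: LiN(SiMe3)2, THF, −78 °C; then Ac2O, −78 → 0 °C
Reagents that add atoms: acetic anhydride, CC(=O)OC(C)=O
Why: Kinetic α′-deprotonation of the enone at C6 and O-acetylation of the cross-conjugated lithium dienolate give the homoannular dienyl acetate, the low temperature and hindered silylamide base avoiding γ-deprotonation and loss of HBr.

Step 6
Reactants: 6 12-bromo-13,14,15,16-tetranorlabda-6,8-dien-7-yl acetate
Product: 8 12-bromo-9α-hydroxy-6-oxo-13,14,15,16-tetranorlabd-7-en-7-yl acetate, via endoperoxide 7 (not isolated)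
Conditions: O2, tetraphenylporphyrin (cat.), visible light, CH2Cl2, −20 °C; then Et3N, 0 °C
Reagents that add atoms: dioxygen, O=O
Why: Singlet oxygen adds [4+2] across C6/C9 of the cisoid ring B diene from the α face (the β face is shielded by the axial C10 and C4 methyls, as in 5,7-diene steroid peroxides), setting the 9α C–O bond, and the Kornblum–DeLaMare rearrangement removes the only peroxide α-hydrogen (H6) to give the 6-ketone and the free 9α-hydroxyl.

Step 7
Reactants: 8 12-bromo-9α-hydroxy-6-oxo-13,14,15,16-tetranorlabd-7-en-7-yl acetate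
Product: 10 12-bromo-9α-hydroxy-7-oxo-13,14,15,16-tetranorlabdan-6β-yl acetate, via hydroxy enol acetate 9 (not isolated)
Conditions: NaBH4, CeCl3·7H2O, MeOH–THF, −78 °C; aq NH4Cl; then Et3N, CH2Cl2, 25 °C
Reagents that add atoms: none
Why: Luche 1,2-reduction from the open α face gives the axial 6β-alcohol (C6 set), whose neighbouring enol acetate hands its acetyl from O7 to O6 (1,2-acyl migration driven by enol ester → ketone, the same sense as the 7→6 acetyl shift of forskolin-type ring B diols), and the freed enol ketonises by axial β-face protonation at C8 to the equatorial, thermodynamically preferred 8α-methyl (C8 set).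

Step 8
Reactants: 11 dihydrofuran-3(2H)-one
Product: 12 2,5-dihydrofuran-3-yl trifluoromethanesulfonate
Conditions: LiN(SiMe3)2, THF, −78 °C; then PhNTf2, −78 → 0 °C
Reagents that add atoms: N-phenylbis(trifluoromethanesulfonimide), O=S(=O)(N(c1ccccc1)S(=O)(=O)C(F)(F)F)C(F)(F)F
Why: Kinetic enolisation away from the ring oxygen (C4) and O-triflation give the 2,5-dihydrofuran enol triflate.

Step 9
Reactants: 10 12-bromo-9α-hydroxy-7-oxo-13,14,15,16-tetranorlabdan-6β-yl acetate; 12 2,5-dihydrofuran-3-yl trifluoromethanesulfonate
Product: 13 6β-acetoxy-15,16-epoxy-9α-hydroxylabd-13-en-7-one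
Conditions: NiBr2·dme (10 mol %), 4,4′-di-tert-butyl-2,2′-bipyridine (12 mol %), Mn powder, NaI (0.5 equiv), DMA, 25 °C
Reagents that add atoms: none
Why: Nickel-catalysed reductive cross-electrophile coupling of a primary alkyl bromide with an alkenyl triflate (zerovalent manganese as terminal reductant) forms the C12–C13 bond without base or organometallic reagents, so the β-hydroxy ketone, the α-acetoxy ketone and the free tertiary alcohol are tolerated and no stereocentre is touched.

Step 10
Reactants: 13 6β-acetoxy-15,16-epoxy-9α-hydroxylabd-13-en-7-one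
Product: 14 (13R)-6β-acetoxy-9α,13:15,16-diepoxylabd-14-en-7-one
Conditions: Pd(OCOCF3)2 (10 mol %), tBu-PyOx (15 mol %) of the appropriate hand to set (13R), Na2CO3, 3 Å sieves, O2 (1 atm), toluene, 45 °C
Reagents that add atoms: none
Why: Proposed new method: a ligand-controlled aerobic oxa-Wacker spirocyclisation in which the tertiary 9α-hydroxyl adds 5-exo to C13 of the 2,5-dihydrofuran alkene bound to divalent palladium and the resulting C14–Pd species can β-hydride-eliminate only toward C15 (C13 is quaternary), which unveils the C14=C15 enol ether while zerovalent palladium is reoxidised by O2; the chiral pyridine–oxazoline ligand is meant to deliver O9 to the Re face of C13 to set (13R), although which ligand antipode is matched cannot be predicted and must be found by screening; carbonate and sieves keep the acid-labile spiro enol ether from reopening to the furan; the closest known reaction type is the aerobic Pd(OCOCF3)2/pyridine-type Wacker oxidative cyclisation of alcohols, phenols and sulfonamides onto trisubstituted alkenes, not yet shown for a tertiary alcohol adding to a cyclic allyl ether with enol-ether-forming elimination.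

**Compound list**

1 | (+)-sclareolide, (3aR,5aS,9aS,9bR)-3a,6,6,9a-tetramethyldecahydronaphtho[2,1-b]furan-2(1H)-one | C1C[C@@]3(C)OC(=O)C[C@@H]3[C@@]2(C)CCCC(C)(C)[C@H]12 | starting material
2 | methyl 13,14,15,16-tetranorlabd-8-en-12-oate (5S,10S) | C1CC(C)=C(CC(=O)OC)[C@@]2(C)CCCC(C)(C)[C@H]12 | intermediate
3 | 13,14,15,16-tetranorlabd-8-en-12-ol (5S,10S) | C1CC(C)=C(CCO)[C@@]2(C)CCCC(C)(C)[C@H]12 | intermediate
4 | 12-bromo-13,14,15,16-tetranorlabd-8-ene (5S,10S) | C1CC(C)=C(CCBr)[C@@]2(C)CCCC(C)(C)[C@H]12 | intermediate
5 | 12-bromo-13,14,15,16-tetranorlabd-8-en-7-one (5S,10S) | C1C(=O)C(C)=C(CCBr)[C@@]2(C)CCCC(C)(C)[C@H]12 | intermediate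
6 | 12-bromo-13,14,15,16-tetranorlabda-6,8-dien-7-yl acetate (5S,10S) | C1=C(OC(C)=O)C(C)=C(CCBr)[C@@]2(C)CCCC(C)(C)[C@H]12 | intermediate
7 | 12-bromo-6α,9α-epidioxy-13,14,15,16-tetranorlabd-7-en-7-yl acetate (endoperoxide, peroxide bridge on the α face) | [C@H]1(OO3)C(OC(C)=O)=C(C)[C@]3(CCBr)[C@@]2(C)CCCC(C)(C)[C@H]12 | intermediate
8 | 12-bromo-9α-hydroxy-6-oxo-13,14,15,16-tetranorlabd-7-en-7-yl acetate | C1(=O)C(OC(C)=O)=C(C)[C@](O)(CCBr)[C@@]2(C)CCCC(C)(C)[C@H]12 | intermediate
9 | 12-bromo-6β,9α-dihydroxy-13,14,15,16-tetranorlabd-7-en-7-yl acetate | O[C@@H]1C(OC(C)=O)=C(C)[C@](O)(CCBr)[C@@]2(C)CCCC(C)(C)[C@H]12 | intermediate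
10 | 12-bromo-9α-hydroxy-7-oxo-13,14,15,16-tetranorlabdan-6β-yl acetate (5S,6S,8S,9R,10S; 8α-methyl) | CC(=O)O[C@@H]1C(=O)[C@@H](C)[C@](O)(CCBr)[C@@]2(C)CCCC(C)(C)[C@H]12 | intermediate
11 | dihydrofuran-3(2H)-one | O=C1CCOC1 | starting material
12 | 2,5-dihydrofuran-3-yl trifluoromethanesulfonate | O=S(=O)(OC1=CCOC1)C(F)(F)F | intermediate
13 | 6β-acetoxy-15,16-epoxy-9α-hydroxylabd-13-en-7-one (5S,6S,8S,9R,10S) | CC(=O)O[C@@H]1C(=O)[C@@H](C)[C@](O)(CCC3=CCOC3)[C@@]2(C)CCCC(C)(C)[C@H]12 | intermediate
14 | (5S,6S,8S,9R,10S,13R)-6β-acetoxy-9α,13:15,16-diepoxylabd-14-en-7-one (CNP0224709.1) | CC(=O)O[C@@H]1C(=O)[C@@H](C)[C@]2(CC[C@]3(C=COC3)O2)[C@@]2(C)CCCC(C)(C)[C@H]12 | target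

**Step count and risks**

Total steps: 10. Longest linear sequence: 9 (steps 1–7, 9, 10; step 8 is the side branch).

Steps most likely to fail:

Step 10 (the proposed spirocyclisation). Likely failure modes are aromatisation of the 2,5-dihydrofuran to the furan through allylic C–H palladation, sluggish attack by the hindered axial tertiary alcohol, and poor facial control at C13 with either ligand antipode. The fallback uses known chemistry, sets out from 13 and returns at 14. Iodoetherification (N-iodosuccinimide, NaHCO3, MeCN, 0 °C) adds O9 to C13 and iodine to C14 in anti fashion (5-exo, Markovnikov) and gives the 14-iodo-14,15-dihydro spiro ether F1; the C13 epimers are separated at this stage. Dehydroiodination (DBU, toluene, 60 °C) can remove hydrogen only from C15 and gives the C14=C15 enol ether 14.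

Step 6 (singlet-oxygen [4+2] and Kornblum–DeLaMare). The acetoxy group lowers the diene reactivity, so an ene reaction at the tetrasubstituted C8=C9 bond may compete, and the α-acetoxy enone product is an active acyl donor next to the 9-hydroxyl. The fallback installs the two oxygens one at a time, sets out from 5 and returns at 8. Nucleophilic epoxidation (H2O2, NaOH, MeOH, 0 °C) from the α face gives the 8α,9α-epoxy ketone F2. Samarium diiodide (THF–MeOH, −78 °C) opens it to the 9α-hydroxy-8α-methyl ketone F3. Riley oxidation (SeO2, dioxane, 80 °C) of the C6 methylene gives the diosphenol F4 (7-hydroxy-7-en-6-one tautomer). Acetylation of its enol hydroxyl (Ac2O, pyridine, 0 °C) gives 8.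

Step 7 (reduction with acetyl shift). The acetyl may be lost to methanol, may go to O9, or the C7 ketone may be released while hydride is still present and be over-reduced. The fallback replaces the intramolecular transfer by acetylation and selective deacylation, sets out from 8 and returns at 10. The Luche reduction is run as before and 9 is isolated at low temperature without base. Forced acetylation of the 6β-hydroxyl (Ac2O, DMAP, pyridine, 40 °C) gives the 6β,7-diacetate F5. Morpholine (THF, 0 °C) then cleaves only the activated enol acetate, and the enol ketonises to 10.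

**Further compounds**

F1 | step 10 | 6β-acetoxy-9α,13:15,16-diepoxy-14-iodolabdan-7-one, iodine anti to O9, C13 arranged as in 14 (13S,14S by CIP) | CC(=O)O[C@@H]1C(=O)[C@@H](C)[C@]2(CC[C@]3([C@@H](I)COC3)O2)[C@@]2(C)CCCC(C)(C)[C@H]12
F2 | step 6 | 12-bromo-8α,9α-epoxy-13,14,15,16-tetranorlabdan-7-one | C1C(=O)[C@@]3(C)O[C@@]3(CCBr)[C@@]2(C)CCCC(C)(C)[C@H]12
F3 | step 6 | 12-bromo-9α-hydroxy-13,14,15,16-tetranorlabdan-7-one (8α-methyl) | C1C(=O)[C@@H](C)[C@](O)(CCBr)[C@@]2(C)CCCC(C)(C)[C@H]12
F4 | step 6 | 12-bromo-7,9α-dihydroxy-13,14,15,16-tetranorlabd-7-en-6-one (diosphenol) | C1(=O)C(O)=C(C)[C@](O)(CCBr)[C@@]2(C)CCCC(C)(C)[C@H]12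
F5 | step 7 | 12-bromo-9α-hydroxy-13,14,15,16-tetranorlabd-7-ene-6β,7-diyl diacetate | CC(=O)O[C@@H]1C(OC(C)=O)=C(C)[C@](O)(CCBr)[C@@]2(C)CCCC(C)(C)[C@H]12
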